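The readings stem from a simulated flask for an exercise; the scatter is artificial.

**The trap.** A free base in the flask tempts you to count it as the acid's taker. Yet elm and cedar, at 0.50 equiv and 0.73 equiv of it, read electrophile 30.3 % and 30.1 % at 6.00 min, with a scatter of 0.5 percentage points.

| setting | elm | cedar | Tuesday's | Friday's |
|---|---|---|---|---|
| electrophile | 0.10 M | 0.10 M | 0.10 M | 0.10 M |
| nucleophile | 1.05 equiv | 1.05 equiv | 1.05 equiv | 1.05 equiv |
| free base | 0.50 equiv | 0.73 equiv | 0.800 equiv | 1.20 equiv |
| remark | run made earlier | run made earlier |  |  |
| time |  |  | 12 min | 12 min |

- elm (time / min: electrophile / %, target / %): 1.50: 50.2, 48.0; 3.00: 41.7, 55.2; 5.00: 33.6, 62.5; 6.00: 30.3, 65.7; 8.00: 24.4, 69.8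
- cedar (time / min: electrophile / %, target / %): 1.50: 50.2, 48.2; 3.00: 41.4, 56.0; 5.00: 34.3, 61.7; 6.00: 30.1, 64.8; 8.00: 25.5, 69.7

(each reading ± 0.5 percentage points)

* part of the electrophile that has reacted at the end, Tuesday's
* part of the electrophile that has reacted at the end, Friday's
* what raising the equivalents of free base from its lowest to its highest value here does to the part of the electrophile that has reacted (changes below 5 percentage points count as none) (it falls / it rises / no change)

- on the list of suspects stand: electrophile + nucleophile -> acid set free + target; nucleophile + acid set free <-> protonated nucleophile; acid set free + free base <-> salt of the base; nucleophile + target -> over-reaction product; acid set free -> by-product carried off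

**What matters.** The difference in free base therefore moved little between these two runs at that reading. Time does matter: elm's electrophile still fell from 30.3 % to 24.4 % by 8.00 min. The nucleophile charge matters directly. While nucleophile takes the acid, divide its rate of loss by the electrophile's: the ratio is two, one reacting and one protonated, and time drops out. Nucleophile is then the limiting reagent, and the burst ceiling, its equivalents over two, is 52.5 %. Elm had reacted 49.8 % at 1.50 min, below that, and 75.6 % at 8.00 min, above it. Carrying off acid gives nucleophile back, so two acids carried off buy one electrophile past the ceiling.

**The forecast.** It gives 83 % (80.5 % to 85.5 %) for Tuesday's, 83.5 % (80.5 % to 88 %) for Friday's, and no change, since “the free base seems not to capture the acid appreciably”.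

**The result.** Tuesday's gives 82.6 % and Friday's 82.6 %, and raising the free base from its lowest to its highest value here gives no change, a change of 0.006 points, as forecast. In Tuesday's, 99.6 % of the free base is still free at the end.

    electrophile + nucleophile → acid set free + target (k = 0.234 L mol⁻¹ s⁻¹)
    nucleophile + acid set free ⇌ protonated nucleophile, settled at all times (K = 9300 L mol⁻¹)
    acid set free + free base ⇌ salt of the base (K = 24.0 L mol⁻¹, k = 6.01 L mol⁻¹ s⁻¹)
    nucleophile + target → over-reaction product (k = 0.0208 L mol⁻¹ s⁻¹)
    acid set free → by-product carried off (k = 0.320 s⁻¹)

Tuesday's stands 30 points past the ceiling. Its by-product, c(by-product carried off) = 0.0732 M, pays for 36.6 % at two per electrophile, and the over-reaction product, 7.73 %, used nucleophile too.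

**Second flask.** In a neighbour flask, Tuesday's with 4.20 equiv of nucleophile, the ceiling is 210 %, above the electrophile charged, so electrophile should go first. Computed, that neighbour reaches 100 %, with electrophile first out at 0 % and 34 % of the nucleophile left.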